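## Retrosynthetic overview

- The strategy rests on ring B: C3' and C5', the two carbons ortho to the C4' hydroxyl, each carry a 3-methylbut-2-enyl group, while C6 and C8 of ring A (ortho to the C7 hydroxyl) are unsubstituted and C2 is a base-labile (S)-stereocenter.
- Both aryl–CH2 bonds at C3' and C5' are disconnected together. This leads back to unprotected (S)-liquiritigenin and two molecules of dimethylallyl diphosphate, joined in the forward direction by an aromatic prenyltransferase.
- (S)-Liquiritigenin is traced to isoliquiritigenin by an enzymatic oxa-Michael closure of ring C, which sets C2. Dimethylallyl diphosphate is traced to prenol by two ATP-dependent kinase steps.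
- Ring order: rings A and B come with isoliquiritigenin, ring C is closed in step 1, and no ring is formed afterwards.

Key step: step 3

Assumption: the prenyltransferase of step 3 is the member of a small panel of soluble recombinant enzymes (lead: AtaPT from Aspergillus terreus, wild type or an acceptor-pocket variant) that shows the ring B 3',5'-selectivity in an analytical screen; the route is written for that enzyme.

## Route

Step 1
Reactants: 1 isoliquiritigenin, (E)-1-(2,4-dihydroxyphenyl)-3-(4-hydroxyphenyl)prop-2-en-1-one
Product: 2 (S)-liquiritigenin, (2S)-7-hydroxy-2-(4-hydroxyphenyl)chroman-4-one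
Conditions: recombinant Medicago sativa chalcone isomerase (legume class accepting 6'-deoxychalcones), HEPES 50 mM pH 7.0, 5% DMSO, 25 °C, dark; EtOAc extraction, SiO2
Reagents that add atoms: none
Why: Enzymatic intramolecular oxa-Michael addition (6-endo-trig) of the 2'-phenoxide to the enone, in which the active site exposes a single face of the β-carbon and so should set C2 as (S), while the non-enzymatic racemic cyclisation of a 6'-deoxychalcone is slow at pH 7.

Step 2
Reactants: 3 prenol, 3-methylbut-2-en-1-ol
Product: 5 dimethylallyl diphosphate, via dimethylallyl phosphate 4 (not isolated)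
Conditions: ATP (2.4 equiv), Escherichia coli hydroxyethylthiazole kinase (ThiM), Methanocaldococcus jannaschii isopentenyl phosphate kinase, MgCl2, Tris-HCl pH 7.8, 37 °C; ultrafiltration, DEAE anion exchange (NH4HCO3 gradient), lyophilised as the ammonium salt
Reagents that add atoms: adenosine 5'-triphosphate (ATP), C1=NC(=C2C(=N1)N(C=N2)[C@H]3[C@@H]([C@@H]([C@H](O3)COP(=O)(O)OP(=O)(O)OP(=O)(O)O)O)O)N
Why: Two consecutive enzymatic phosphoryl transfers from ATP (a promiscuous alcohol kinase gives the monophosphate 4 and isopentenyl phosphate kinase gives the diphosphate), a known two-kinase cascade for prenol that keeps the acid-labile allylic diphosphate at pH near 8 throughout.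

Step 3
Reactants: 2 (S)-liquiritigenin; 5 dimethylallyl diphosphate (two molecules per molecule of 2)
Product: 7 abyssinone-IV, (2S)-7-hydroxy-2-[4-hydroxy-3,5-bis(3-methylbut-2-enyl)phenyl]chroman-4-one, via (2S)-3'-prenylliquiritigenin 6 (not isolated)
Conditions: AtaPT-type aromatic prenyltransferase (panel-selected), 5 (3.5 equiv, in portions), Tris-HCl 50 mM pH 7.0–7.5, CaCl2 5 mM, 5% DMSO, 30 °C; EtOAc extraction, reversed-phase chromatography
Reagents that add atoms: none
Why: Proposed new method: the enzyme ionises 5 to a dimethylallyl cation–diphosphate pair held over ring B, C3' (ortho to the C4' hydroxyl, which is hydrogen-bonded to an active-site base) attacks the primary carbon of the cation and loss of the C3' proton restores the arene to give 6, which is released, rebinds with ring B turned by 180° about the C2–C1' axis and is alkylated at C5' in a second cycle. The closest known reaction type is the enzymatic Friedel–Crafts C-monoprenylation of flavanones, isoflavones and 4-hydroxyphenylpyruvate ortho to a phenol by DMATS-type and ABBA-fold prenyltransferases, together with consecutive prenyl transfers by promiscuous members of these families; a 3',5'-double prenylation of a flavanone ring B has not been shown. No ring is closed and no stereocenter is formed: C2 is carried over from 2, and the near-neutral buffer should suppress the retro-oxa-Michael opening that would racemise it. The step needs ring B over C6 and C8 of ring A, carbon over oxygen, normal over reverse attachment, and acceptance of 6 for the second transfer. The substrate helps in that ring B is a simple para-alkylphenol with two equivalent ortho carbons while ring A is deactivated by the carbonyl para to the C7 hydroxyl, but the decisive control is the acceptor pocket and would be secured by screening and, if needed, engineering. Acid-promoted chemical prenylation is not an option because it would alkylate both rings and cyclise ortho-prenylphenols to 2,2-dimethylchromans.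

## Compound list

1 | isoliquiritigenin, (E)-1-(2,4-dihydroxyphenyl)-3-(4-hydroxyphenyl)prop-2-en-1-one | O=C(/C=C/c1ccc(O)cc1)c1ccc(O)cc1O | starting material
2 | (S)-liquiritigenin, (2S)-7-hydroxy-2-(4-hydroxyphenyl)chroman-4-one | Oc1ccc([C@@H]2CC(=O)c3ccc(O)cc3O2)cc1 | intermediate
3 | prenol, 3-methylbut-2-en-1-ol | CC(C)=CCO | starting material
4 | dimethylallyl phosphate, 3-methylbut-2-enyl dihydrogen phosphate | CC(C)=CCOP(=O)(O)O | intermediate
5 | dimethylallyl diphosphate | CC(C)=CCOP(=O)(O)OP(=O)(O)O | intermediate
6 | (2S)-3'-prenylliquiritigenin, (2S)-7-hydroxy-2-[4-hydroxy-3-(3-methylbut-2-enyl)phenyl]chroman-4-one | CC(C)=CCc1cc([C@@H]2CC(=O)c3ccc(O)cc3O2)ccc1O | intermediate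
7 | abyssinone-IV, (2S)-7-hydroxy-2-[4-hydroxy-3,5-bis(3-methylbut-2-enyl)phenyl]chroman-4-one | CC(C)=CCc1cc([C@@H]2CC(=O)c3ccc(O)cc3O2)cc(CC=C(C)C)c1O | target

## Step count

Total steps: 3. Longest linear sequence: 2 steps (1 → 2 → 7, or 3 → 5 → 7).

## Steps most likely to fail

**Step 3 (proposed new method).** The transfer may go to C6 or C8 of ring A or to a phenol oxygen, may stop after the first prenyl group, or may attach the reverse (1,1-dimethylallyl) terminus. Hydrolysis of 5 in the buffer competes, and slow reversible opening of ring C could erode the C2 configuration.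

Fallback, setting out from 3 and returning at 7, with both prenyl groups installed before the flavanone is built:
- Prenol 3 would be converted with PBr3 (Et2O, 0 °C) into prenyl bromide F1.
- F1 would C-alkylate the phenoxide of commercial 4-hydroxybenzaldehyde twice (aqueous KOH, room temperature) to give 4-hydroxy-3,5-bis(3-methylbut-2-enyl)benzaldehyde F2, separated by chromatography from mono-C- and O-alkylated material.
- The phenol would be capped (MOMCl, iPr2NEt, CH2Cl2) as 4-(methoxymethoxy)-3,5-bis(3-methylbut-2-enyl)benzaldehyde F3.
- Commercial 2,4-dihydroxyacetophenone would be protected at the non-chelated hydroxyl (MOMCl, K2CO3, acetone) as 1-[2-hydroxy-4-(methoxymethoxy)phenyl]ethanone F4.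
- Claisen–Schmidt condensation of F3 with F4 (KOH, EtOH/H2O, room temperature) should give the protected chalcone (E)-1-[2-hydroxy-4-(methoxymethoxy)phenyl]-3-[4-(methoxymethoxy)-3,5-bis(3-methylbut-2-enyl)phenyl]prop-2-en-1-one F5.
- Dilute HCl in MeOH at 40 °C, monitored so that the ortho-prenylphenol does not cyclise, should release (E)-1-(2,4-dihydroxyphenyl)-3-[4-hydroxy-3,5-bis(3-methylbut-2-enyl)phenyl]prop-2-en-1-one F6.
- NaOAc in refluxing EtOH would close ring C to racemic abyssinone-IV F7.
- Preparative HPLC on an amylose tris(3,5-dimethylphenylcarbamate) phase would separate 7 from (R)-abyssinone-IV F8, which can be re-equilibrated with NaOAc and recycled.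

**Step 1.** Conversion may stall as the chalcone–flavanone equilibrium is approached, and non-enzymatic cyclisation and reopening at the buffer pH may lower the enantiopurity.

Fallback, setting out from 1 and returning at 2, replacing asymmetric catalysis by resolution: 1 would be cyclised with NaOAc in refluxing EtOH/H2O to racemic liquiritigenin F9. Preparative HPLC on a chiral polysaccharide phase would then give 2 and (R)-liquiritigenin F10, the latter being returned to the NaOAc equilibration.

**Step 2.** The cascade may stop at the monophosphate through ADP inhibition or low activity of the first kinase on the non-native alcohol, and the allylic diphosphate may solvolyse during anion-exchange isolation.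

Fallback, setting out from 3 and returning at 5, by chemical diphosphorylation: Corey–Kim chlorination of 3 (N-chlorosuccinimide, Me2S, CH2Cl2, −30 to 0 °C) would give prenyl chloride F11. Displacement with tris(tetra-n-butylammonium) hydrogen diphosphate, (nBu4N)3HP2O7, in MeCN, followed by exchange to the ammonium form and cellulose chromatography, should give 5.

## Further compounds

F1 | step 3 | prenyl bromide, 1-bromo-3-methylbut-2-ene | CC(C)=CCBr
F2 | step 3 | 4-hydroxy-3,5-bis(3-methylbut-2-enyl)benzaldehyde | CC(C)=CCc1cc(C=O)cc(CC=C(C)C)c1O
F3 | step 3 | 4-(methoxymethoxy)-3,5-bis(3-methylbut-2-enyl)benzaldehyde | COCOc1c(CC=C(C)C)cc(C=O)cc1CC=C(C)C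
F4 | step 3 | 1-[2-hydroxy-4-(methoxymethoxy)phenyl]ethanone | COCOc1ccc(C(C)=O)c(O)c1
F5 | step 3 | (E)-1-[2-hydroxy-4-(methoxymethoxy)phenyl]-3-[4-(methoxymethoxy)-3,5-bis(3-methylbut-2-enyl)phenyl]prop-2-en-1-one | COCOc1ccc(C(=O)/C=C/c2cc(CC=C(C)C)c(OCOC)c(CC=C(C)C)c2)c(O)c1
F6 | step 3 | (E)-1-(2,4-dihydroxyphenyl)-3-[4-hydroxy-3,5-bis(3-methylbut-2-enyl)phenyl]prop-2-en-1-one | CC(C)=CCc1cc(/C=C/C(=O)c2ccc(O)cc2O)cc(CC=C(C)C)c1O
F7 | step 3 | racemic abyssinone-IV, 7-hydroxy-2-[4-hydroxy-3,5-bis(3-methylbut-2-enyl)phenyl]chroman-4-one | CC(C)=CCc1cc(C2CC(=O)c3ccc(O)cc3O2)cc(CC=C(C)C)c1O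
F8 | step 3 | (R)-abyssinone-IV, (2R)-7-hydroxy-2-[4-hydroxy-3,5-bis(3-methylbut-2-enyl)phenyl]chroman-4-one | CC(C)=CCc1cc([C@H]2CC(=O)c3ccc(O)cc3O2)cc(CC=C(C)C)c1O
F9 | step 1 | racemic liquiritigenin, 7-hydroxy-2-(4-hydroxyphenyl)chroman-4-one | Oc1ccc(C2CC(=O)c3ccc(O)cc3O2)cc1
F10 | step 1 | (R)-liquiritigenin, (2R)-7-hydroxy-2-(4-hydroxyphenyl)chroman-4-one | Oc1ccc([C@H]2CC(=O)c3ccc(O)cc3O2)cc1
F11 | step 2 | prenyl chloride, 1-chloro-3-methylbut-2-ene | CC(C)=CCCl
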